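## Retrosynthetic overview

- Target ⇐ global desilylation of its penta-silyl ether; the stilbene C(aryl)–C(vinyl) bond ⇐ Mizoroki–Heck coupling of a 6-chloro-2,3-dihydrobenzofuran with a protected 4-vinylguaiacol.
- C3–aryl bond and both stereocentres ⇐ Pd-catalysed enantioselective dearomative reductive Heck (syn-hydroarylation) of a 2-arylbenzofuran with 3,5-bis(silyloxy)bromobenzene (proposed new step).
- Furan ring ⇐ domino Sonogashira/5-endo-dig cyclisation of 5-chloro-2-iodoresorcinol with a guaiacyl alkyne. This is the only ring built; all four benzene rings are bought.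
- Arene blocks: catechol → protected 4-bromoguaiacol (→ alkyne and styrene); 3-chlorophenol and 3-bromophenol → meta C–H borylation/oxidation → 5-haloresorcinol units.

Assumptions:
- The target SMILES corresponds to the (2S,3S), 2,3-trans dihydrobenzofuran.
- The sense of induction of the chiral ligand in Step 16 cannot be predicted; the ligand enantiomer that gives the (2S,3S) series is used.
- Compounds that supply skeletal carbons are numbered as starting materials; MeI, halogenating agents, silyl chlorides, boron reagents and oxidants are treated as reagents.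

## Route

**Step 1**
Reactants: 1 catechol
Product: 2 guaiacol (2-methoxyphenol)
Conditions: MeI (1.0 equiv), K2CO3, acetone, reflux; catechol used in excess (2–3 equiv)
Reagents that add atoms: iodomethane, CI
Why: Williamson O-methylation; excess catechol makes the mono-ether dominant, and catechol/veratrole are removed by aqueous/base partitioning.

**Step 2**
Reactants: 2 guaiacol
Product: 3 4-bromo-2-methoxyphenol
Conditions: NBS (1.0 equiv), MeCN, 0 °C
Reagents that add atoms: N-bromosuccinimide, O=C1CCC(=O)N1Br
Why: Electrophilic aromatic bromination; the free OH is the dominant director, so Br enters para to OH (meta to OMe).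

**Step 3**
Reactants: 3 4-bromo-2-methoxyphenol
Product: 4 (4-bromo-2-methoxyphenoxy)triisopropylsilane
Conditions: TIPSCl, imidazole, DMF, rt
Reagents that add atoms: triisopropylsilyl chloride, CC(C)[Si](Cl)(C(C)C)C(C)C
Why: Phenol O-silylation; the aryl TIPS ether tolerates the Pd, Grignard and mild carbonate steps that follow.

**Step 4**
Reactants: 4 (4-bromo-2-methoxyphenoxy)triisopropylsilane; 5 ethynyltrimethylsilane
Product: 6 {[3-methoxy-4-(triisopropylsilyloxy)phenyl]ethynyl}trimethylsilane
Conditions: Pd(PhCN)2Cl2 (3 mol %), P(t-Bu)3 (6 mol %), CuI (2 mol %), i-Pr2NH, dioxane, rt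
Reagents that add atoms: none
Why: Sonogashira coupling; the bulky electron-rich phosphine lets the electron-rich aryl bromide couple at room temperature.

**Step 5**
Reactants: 6
Product: 7 (4-ethynyl-2-methoxyphenoxy)triisopropylsilane
Conditions: K2CO3 (0.2 equiv), MeOH/THF, 0 °C, 30 min
Reagents that add atoms: none
Why: Base-mediated protodesilylation of the alkynyl C–SiMe3 bond, which is far faster than cleavage of the hindered aryl O–TIPS ether under catalytic carbonate at 0 °C.

**Step 6**
Reactants: 4 (4-bromo-2-methoxyphenoxy)triisopropylsilane; 8 vinylmagnesium bromide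
Product: 9 (4-ethenyl-2-methoxyphenoxy)triisopropylsilane
Conditions: Pd(dppf)Cl2 (3 mol %), THF, 50 °C; product stored cold with BHT
Reagents that add atoms: none
Why: Kumada–Corriu cross-coupling; it is fluoride- and water-free, so the silyl ether survives.

**Step 7**
Reactants: 10 3-chlorophenol
Product: 11 (3-chlorophenoxy)triisopropylsilane
Conditions: TIPSCl, imidazole, DMF, rt
Reagents that add atoms: triisopropylsilyl chloride, CC(C)[Si](Cl)(C(C)C)C(C)C
Why: O-silylation; the bulky OTIPS group blocks the ortho C–H bonds in the next step.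

**Step 8**
Reactants: 11
Product: 12 3-chloro-5-(triisopropylsilyloxy)phenol
Conditions: (i) [Ir(OMe)(cod)]2 (1.5 mol %), dtbpy (3 mol %), B2pin2, THF, 80 °C; (ii) Oxone, acetone/H2O, rt, 15 min (one pot)
Reagents that add atoms: Oxone (KHSO5, supplies the phenolic O), OOS(=O)(=O)[O-].[K+]; B2pin2 is used but leaves no atoms in the product
Why: Sterically controlled Ir-catalysed C–H borylation at C5, the only C–H not ortho to a substituent, followed by oxidation of the aryl–Bpin to the phenol.

**Step 9**
Reactants: 12
Product: 13 5-chlorobenzene-1,3-diol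
Conditions: TBAF, THF, 0 °C; aq. NH4Cl work-up
Reagents that add atoms: none
Why: Fluoride-mediated cleavage of the aryl silyl ether.

**Step 10**
Reactants: 13
Product: 14 5-chloro-2-iodobenzene-1,3-diol
Conditions: I2 (1.05 equiv), NaHCO3, H2O, 0 °C → rt
Reagents that add atoms: iodine, II
Why: Electrophilic aromatic iodination; under aqueous bicarbonate, resorcinols iodinate between the two OH groups, and C4/C6 are further shielded here by the adjacent Cl.

**Step 11**
Reactants: 15 3-bromophenol
Product: 16 (3-bromophenoxy)triisopropylsilane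
Conditions: TIPSCl, imidazole, DMF, rt
Reagents that add atoms: triisopropylsilyl chloride, CC(C)[Si](Cl)(C(C)C)C(C)C
Why: O-silylation, as in Step 7.

**Step 12**
Reactants: 16
Product: 17 3-bromo-5-(triisopropylsilyloxy)phenol
Conditions: (i) [Ir(OMe)(cod)]2 (1.5 mol %), dtbpy (3 mol %), B2pin2, THF, 80 °C; (ii) Oxone, acetone/H2O, rt (one pot)
Reagents that add atoms: Oxone (KHSO5, supplies the phenolic O), OOS(=O)(=O)[O-].[K+]; B2pin2 leaves no atoms in the product
Why: Ir-catalysed meta C–H borylation (aryl bromide tolerated) followed by C–B oxidation, as in Step 8.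

**Step 13**
Reactants: 17
Product: 18 1-bromo-3,5-bis(triisopropylsilyloxy)benzene
Conditions: TIPSCl, imidazole, DMF, rt
Reagents that add atoms: triisopropylsilyl chloride, CC(C)[Si](Cl)(C(C)C)C(C)C
Why: O-silylation of the remaining phenol gives the symmetric ring-B aryl bromide.

**Step 14**
Reactants: 7 (4-ethynyl-2-methoxyphenoxy)triisopropylsilane; 14 5-chloro-2-iodobenzene-1,3-diol
Product: 19 6-chloro-2-[3-methoxy-4-(triisopropylsilyloxy)phenyl]-1-benzofuran-4-ol
Conditions: Pd(PPh3)2Cl2 (3 mol %), CuI (5 mol %), Et3N, DMF (degassed), rt → 70 °C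
Reagents that add atoms: none
Why: Domino Sonogashira coupling (C–I reacts, C–Cl does not) and 5-endo-dig cyclisation of the ortho-alkynylphenol forms the furan ring; the iodoresorcinol is symmetric, so either OH gives the same benzofuran and the other becomes the 4-OH.

**Step 15**
Reactants: 19
Product: 20 tert-butyl({6-chloro-2-[3-methoxy-4-(triisopropylsilyloxy)phenyl]-1-benzofuran-4-yl}oxy)dimethylsilane
Conditions: TBSCl, imidazole, DMF, rt
Reagents that add atoms: tert-butyldimethylsilyl chloride, CC(C)(C)[Si](C)(C)Cl
Why: O-silylation; TBS is chosen as the smaller silyl group next to C3, where the new aryl will be installed.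

**Step 16**
Reactants: 20; 18 1-bromo-3,5-bis(triisopropylsilyloxy)benzene (2.5 equiv)
Product: 21 tert-butyl({(2S,3S)-3-[3,5-bis(triisopropylsilyloxy)phenyl]-6-chloro-2-[3-methoxy-4-(triisopropylsilyloxy)phenyl]-2,3-dihydro-1-benzofuran-4-yl}oxy)dimethylsilane (2,3-trans)
Conditions: Pd2(dba)3 (5 mol %), Xyl-SDP(O) (chiral spiro bisphosphine mono-oxide, 12 mol %; enantiomer chosen for the (2S,3S) product), HCO2H/i-Pr2NEt (2 equiv, syringe pump over 12 h), dioxane/t-AmOH (4:1), 90 °C; ee checked by chiral HPLC and upgraded by crystallisation if needed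
Reagents that add atoms: none (formic acid supplies only H)
Why: Proposed new method: intermolecular enantioselective dearomative reductive Heck (syn-hydroarylation) of a 2-arylbenzofuran. Oxidative addition of 18 gives an electrophilic Ar–Pd(II) on the hemilabile P,O ligand, which inserts the C2=C3 bond in the enantio-determining step; aryl goes to the unsubstituted C3 and Pd to C2, where it is stabilised as an α-oxy η3-benzyl species, while the opposite regiochemistry would create a quaternary C2 and place Pd beside the peri OTBS. The only β-hydrogen (C3–H) is anti to Pd and there is no β-oxygen, so neither re-aromatising β-H elimination nor ring opening is available. Formate exchange, decarboxylation and stereoretentive C–H reductive elimination then place H at C2 on the same face as the new C3-aryl, which gives the 2,3-trans relationship directly, with C3 (S) set by the ligand and C2 (S) following from the syn addition. The closest known reactions are the intramolecular Pd-catalysed asymmetric dearomative reductive Heck cyclisations of indoles and benzofurans and the intermolecular asymmetric reductive Heck hydroarylations of cyclic alkenes.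

**Step 17**
Reactants: 21; 9 (4-ethenyl-2-methoxyphenoxy)triisopropylsilane (1.5 equiv)
Product: 22 penta-silyl ether of the target: tert-butyl({(2S,3S)-3-[3,5-bis(triisopropylsilyloxy)phenyl]-2-[3-methoxy-4-(triisopropylsilyloxy)phenyl]-6-{(E)-2-[3-methoxy-4-(triisopropylsilyloxy)phenyl]ethenyl}-2,3-dihydro-1-benzofuran-4-yl}oxy)dimethylsilane
Conditions: Pd2(dba)3 (3 mol %), [HP(t-Bu)3]BF4 (7 mol %), Cy2NMe (1.5 equiv), dioxane, 100 °C
Reagents that add atoms: none
Why: Mizoroki–Heck reaction of the unhindered aryl chloride using a bulky electron-rich phosphine; syn-insertion and syn-β-hydride elimination give the E-stilbene, and the amine base leaves both stereocentres and the silyl ethers untouched.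

**Step 18**
Reactants: 22
Product: 23 bisisorhapontigenin B, 5-[(2S,3S)-4-hydroxy-2-(4-hydroxy-3-methoxyphenyl)-6-[(E)-2-(4-hydroxy-3-methoxyphenyl)ethenyl]-2,3-dihydro-1-benzofuran-3-yl]benzene-1,3-diol
Conditions: TBAF/AcOH (1:1, 8 equiv), THF, 0 °C → rt, Ar; purification on Sephadex LH-20 or by RP-HPLC
Reagents that add atoms: none
Why: Buffered fluoride desilylation removes the four TIPS and one TBS groups without touching the methyl ethers or the E-alkene, and the buffer avoids phenoxide-driven quinone-methide opening at C2.

## Compound list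

1 | catechol | Oc1ccccc1O | starting material
2 | guaiacol (2-methoxyphenol) | COc1ccccc1O | intermediate
3 | 4-bromo-2-methoxyphenol | COc1cc(Br)ccc1O | intermediate
4 | (4-bromo-2-methoxyphenoxy)triisopropylsilane | COc1cc(Br)ccc1O[Si](C(C)C)(C(C)C)C(C)C | intermediate
5 | ethynyltrimethylsilane | C#C[Si](C)(C)C | starting material
6 | {[3-methoxy-4-(triisopropylsilyloxy)phenyl]ethynyl}trimethylsilane | COc1cc(C#C[Si](C)(C)C)ccc1O[Si](C(C)C)(C(C)C)C(C)C | intermediate
7 | (4-ethynyl-2-methoxyphenoxy)triisopropylsilane | COc1cc(C#C)ccc1O[Si](C(C)C)(C(C)C)C(C)C | intermediate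
8 | vinylmagnesium bromide | C=C[Mg]Br | starting material
9 | (4-ethenyl-2-methoxyphenoxy)triisopropylsilane | COc1cc(C=C)ccc1O[Si](C(C)C)(C(C)C)C(C)C | intermediate
10 | 3-chlorophenol | Oc1cccc(Cl)c1 | starting material
11 | (3-chlorophenoxy)triisopropylsilane | CC(C)[Si](Oc1cccc(Cl)c1)(C(C)C)C(C)C | intermediate
12 | 3-chloro-5-(triisopropylsilyloxy)phenol | Oc1cc(Cl)cc(O[Si](C(C)C)(C(C)C)C(C)C)c1 | intermediate
13 | 5-chlorobenzene-1,3-diol | Oc1cc(O)cc(Cl)c1 | intermediate
14 | 5-chloro-2-iodobenzene-1,3-diol | Oc1cc(Cl)cc(O)c1I | intermediate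
15 | 3-bromophenol | Oc1cccc(Br)c1 | starting material
16 | (3-bromophenoxy)triisopropylsilane | CC(C)[Si](Oc1cccc(Br)c1)(C(C)C)C(C)C | intermediate
17 | 3-bromo-5-(triisopropylsilyloxy)phenol | Oc1cc(Br)cc(O[Si](C(C)C)(C(C)C)C(C)C)c1 | intermediate
18 | 1-bromo-3,5-bis(triisopropylsilyloxy)benzene | Brc1cc(O[Si](C(C)C)(C(C)C)C(C)C)cc(O[Si](C(C)C)(C(C)C)C(C)C)c1 | intermediate
19 | 6-chloro-2-[3-methoxy-4-(triisopropylsilyloxy)phenyl]-1-benzofuran-4-ol | COc1cc(-c2cc3c(O)cc(Cl)cc3o2)ccc1O[Si](C(C)C)(C(C)C)C(C)C | intermediate
20 | 4-O-TBS ether of 19 | COc1cc(-c2cc3c(O[Si](C)(C)C(C)(C)C)cc(Cl)cc3o2)ccc1O[Si](C(C)C)(C(C)C)C(C)C | intermediate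
21 | (2S,3S)-trans-6-chloro-2,3-diaryl-2,3-dihydrobenzofuran, tetra-silyl ether | Clc1cc(O[Si](C)(C)C(C)(C)C)c2c(c1)O[C@H](c1ccc(O[Si](C(C)C)(C(C)C)C(C)C)c(OC)c1)[C@H]2c1cc(O[Si](C(C)C)(C(C)C)C(C)C)cc(O[Si](C(C)C)(C(C)C)C(C)C)c1 | intermediate
22 | penta-silyl ether of the target, (2S,3S), E | COc1cc(/C=C/c2cc(O[Si](C)(C)C(C)(C)C)c3c(c2)O[C@H](c2ccc(O[Si](C(C)C)(C(C)C)C(C)C)c(OC)c2)[C@H]3c2cc(O[Si](C(C)C)(C(C)C)C(C)C)cc(O[Si](C(C)C)(C(C)C)C(C)C)c2)ccc1O[Si](C(C)C)(C(C)C)C(C)C | intermediate
23 | bisisorhapontigenin B | COc1cc(/C=C/c2cc(O)c3c(c2)O[C@H](c2ccc(O)c(OC)c2)[C@H]3c2cc(O)cc(O)c2)ccc1O | target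

## Summary

Total step count: 18

Longest linear sequence: 10 steps (Steps 1–5, then 14–18), which is 56 % of the total.

Steps most likely to fail:

1. **Step 16 (proposed new dearomative reductive Heck).** Risks are hydrodebromination of 18, re-aromatised C3-arylation, low ee and slow insertion next to the 4-OTBS group. Fallback using known chemistry: form the C2–C3 bond by Rh2(PTAD)4-catalysed enantioselective intramolecular C–H insertion of a donor/donor carbene. The carbene comes from MnO2 oxidation of the hydrazone of the corresponding 2-(4-silyloxy-3-methoxybenzyloxy)-4-chloro-6-silyloxyphenyl 3,5-bis(silyloxy)phenyl ketone. This gives the cis-2,3-diaryl-dihydrobenzofuran; C2 is then epimerised under acid to the thermodynamic trans isomer after unmasking the ring-A phenol. Steps 17–18 follow as before.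

2. **Step 17 (Heck on an aryl chloride with a polymerisation-prone, electron-rich styrene).** Fallback: Suzuki–Miyaura coupling of 21 with the (E)-styryl pinacolboronate made by hydroboration of alkyne 7, which fixes the E geometry before the coupling (Pd/XPhos, anhydrous K3PO4).

3. **Step 14 (domino Sonogashira/cyclisation on a free, di-ortho-substituted iodoresorcinol).** Fallback: build the unsubstituted benzofuran first (14 + 5, Sonogashira/cyclisation, C-desilylation, O-silylation), then attach ring A by Pd-catalysed C2–H arylation with bromide 4.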